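**Plan**
- Enabling feature: ring B (C1, C8, C7, C6, C5, C9) hangs on C1 and C5, the two equivalent prenyl-bearing carbons of a symmetrical aroylphloroglucinol (ring A = C1, C2, C3, C4, C5, C9). Its C7 substituent is endo, pointing at C3, so it can be tied to C3 for a time.
- Cuts: first the O-methyl and O-silyl groups, then C10–C2' of the geranyl chain (sp3–sp2 Negishi coupling). The temporary C3–C10 aldol bond is then restored, and C5–C6, C1–C8 and C3–C10 are cut together, leading to diprenyl aroylphloroglucinol 7 and acetoxymethyl enal 12.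
- Forward order: ring A is built aromatic (Hoesch acylation, double C-prenylation, silylation). One operation dearomatises it and closes ring B and a temporary adamantane ring. Retro-aldol/reduction reopens the cage, and the geranyl chain is joined last.
- Stereochemistry: C5 (and with it C1) comes from a cinchoninium phase-transfer catalyst that chooses between enantiotopic faces. C7 endo comes from the aldol trap. The E alkene comes from syn-carboalumination and is kept in the coupling.

Key step: step 9

Remarks on the chemistry (assumptions)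
- Numbering: C1 and C5 are the prenylated bridgeheads, C9 the bridging ketone, C2–C3–C4 the aroyl-bearing bridge, C8 the gem-dimethyl carbon, C7 the geranyl-bearing carbon. C10 is the former aldehyde carbon (geranyl C1').
- The target is written as its C4-enol tautomer, which equilibrates with the C2-enol form of the same compound. The descriptors (1S,5S,7S) refer to the drawn tautomer in this numbering.
- The cinchonine-derived catalyst is assumed to select the enantiotopic face that leads to this series. If the sense is opposite, the pseudoenantiomeric cinchonidinium salt is used.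
- The benzoyl oxygen carries a triisopropylsilyl group, because aryl tert-butyldimethylsilyl ethers are too labile to hydroxide for step 9.
- Intermediates that are not isolated are drawn in neutral form, except 21, which is listed as the sodium enolate that the fragmentation in step 10 forms directly.

**Route**

Step 1
Reactants: 1 phloroglucinol; 2 3-hydroxybenzonitrile
Product: 4 (3-hydroxyphenyl)(2,4,6-trihydroxyphenyl)methanone, via ketiminium chloride 3 (not isolated)
Conditions: ZnCl2, HCl (g), Et2O, 0 → 23 °C; then H2O, 100 °C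
Reagents that add atoms: water, SMILES O (ketone oxygen)
Why: Houben–Hoesch acylation: the ZnCl2/HCl-activated nitrile attacks the very electron-rich phloroglucinol once, because the ketiminium salt 3 is deactivated toward a second attack, and hydrolysis gives the ketone while the meta-hydroxyl of the nitrile is too weak a nucleophile to interfere.

Step 2
Reactants: 4 (3-hydroxyphenyl)(2,4,6-trihydroxyphenyl)methanone; 5 prenyl bromide (2.1 equiv)
Product: 6 (3-hydroxyphenyl)[2,4,6-trihydroxy-3,5-bis(3-methylbut-2-enyl)phenyl]methanone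
Conditions: 5% aq. KOH, 0 °C
Reagents that add atoms: none
Why: Aqueous-base C-prenylation of an acylphloroglucinol (alkylation of an ambident phenoxide): water hydrogen-bonds the phenoxide oxygens so the two free ring carbons, the only C-nucleophilic sites, are alkylated, whereas the isolated 3'-phenoxide has no activated carbon and should react more slowly at oxygen.

Step 3
Reactants: 6 (3-hydroxyphenyl)[2,4,6-trihydroxy-3,5-bis(3-methylbut-2-enyl)phenyl]methanone
Product: 7 [2,4,6-trihydroxy-3,5-bis(3-methylbut-2-enyl)phenyl][3-(triisopropylsilyloxy)phenyl]methanone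
Conditions: i-Pr3SiCl (1.05 equiv), imidazole, DMF, 0 °C
Reagents that add atoms: chlorotriisopropylsilane, SMILES CC(C)[Si](Cl)(C(C)C)C(C)C
Why: Steric differentiation in imidazole-mediated O-silylation: each phloroglucinol hydroxyl is flanked by two ortho substituents and the 2- and 6-hydroxyls are chelated to the ketone, so the bulky silyl chloride should go to the unhindered 3'-hydroxyl.

Step 4
Reactants: 8 diethyl isopropylidenemalonate
Product: 9 2-(propan-2-ylidene)propane-1,3-diol
Conditions: i-Bu2AlH (4.4 equiv), CH2Cl2, −78 → 0 °C; aq. potassium sodium tartrate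
Reagents that add atoms: none
Why: Aluminium hydride 1,2-reduction of both conjugated ester groups: at low temperature i-Bu2AlH delivers hydride to the carbonyl carbons and not to the fully substituted β-carbon, giving the allylic 1,3-diol.

Step 5
Reactants: 9 2-(propan-2-ylidene)propane-1,3-diol
Product: 11 2-(hydroxymethyl)-3-methylbut-2-enyl acetate, via cyclic orthoester 10 (not isolated)
Conditions: MeC(OMe)3, PPTS (cat.), CH2Cl2, 23 °C; then H2O
Reagents that add atoms: trimethyl orthoacetate, SMILES COC(C)(OC)OC; water, SMILES O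
Why: Monoacylation of a symmetrical 1,3-diol through its cyclic orthoester: mild acidic hydrolysis opens 10 to the hydroxy acetate only, which avoids the statistical mixture of a direct acetylation.

Step 6
Reactants: 11 2-(hydroxymethyl)-3-methylbut-2-enyl acetate
Product: 12 2-(acetoxymethyl)-3-methylbut-2-enal
Conditions: MnO2 (excess), CH2Cl2, 23 °C
Reagents that add atoms: none
Why: MnO2 oxidation of a primary allylic alcohol stops at the enal and leaves the allylic acetate untouched.

Step 7
Reactants: 13 6-methylhept-5-en-2-one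
Product: 15 6-methylhept-5-en-1-yne, via enol phosphate 14 (not isolated)
Conditions: LiN(i-Pr)2, THF, −78 °C; ClP(O)(OEt)2, −78 → 23 °C; LiN(i-Pr)2 (2.3 equiv), −78 → 23 °C; aq. NH4Cl
Reagents that add atoms: none
Why: Methyl ketone-to-alkyne conversion through the enol phosphate: the kinetic terminal lithium enolate is trapped as 14, and amide-induced β-elimination of diethyl phosphate gives the lithium acetylide, which is protonated on work-up.

Step 8
Reactants: 15 6-methylhept-5-en-1-yne
Product: 17 (E)-1-iodo-2,6-dimethylhepta-1,5-diene, via alkenylalane 16 (not isolated)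
Conditions: AlMe3 (2 equiv), Cp2ZrCl2 (0.25 equiv), CH2Cl2, 0 → 23 °C; then I2, THF, −30 → 0 °C
Reagents that add atoms: trimethylaluminium, SMILES C[Al](C)C; iodine, SMILES II
Why: Zirconium-catalysed methylalumination (Negishi carboalumination): methyl and aluminium add syn across the terminal alkyne with aluminium on the terminal carbon, and iodinolysis of the C–Al bond with retention fixes the E trisubstituted alkene, the remote trisubstituted alkene being inert.

Step 9
Reactants: 7 [2,4,6-trihydroxy-3,5-bis(3-methylbut-2-enyl)phenyl][3-(triisopropylsilyloxy)phenyl]methanone; 12 2-(acetoxymethyl)-3-methylbut-2-enal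
Product: 20 adamantane aldol (bicyclo[3.3.1]nonane-2,4,9-trione with C3 bonded to carbinol carbon C10 on C7; C10 hydroxyl directed toward C6), via C-alkylated dienone 18 (not isolated), via endo aldehyde 19 (not isolated)
Conditions: O(9)-allyl-N-(9-anthracenylmethyl)cinchoninium bromide (25 mol %), CsOH·H2O (5 equiv), 4 Å MS, CH2Cl2, −50 °C; aq. NH4Cl
Reagents that add atoms: none
Why: Ion-paired with the chiral ammonium cation, the phenoxide of 7 is C-alkylated at one of its two equivalent prenyl-bearing carbons by net displacement of the allylic acetate of 12 (C5–C6, giving 18); the dienolate then adds through the second prenyl-bearing carbon to the β,β-dimethyl enal carbon (C1–C8), the aldehyde enolate is protonated at C7, and the endo aldehyde 19 is captured by aldol addition of the triketone enolate carbon C3 (C3–C10). The closest known reaction type is the alkylative dearomatisation–annulation of diprenyl acylphloroglucinols with α-acetoxymethyl enals under cinchona phase-transfer catalysis, which ends in the same kind of adamantane aldol. Ring B closes by a 6-endo-trig Michael addition and the cage ring by a 6-exo-trig aldol addition. C5 is set by the catalyst and C1 follows because the three-atom bridge can only span C5 and C1 on one face; C7 is epimerisable through the aldehyde enolate, but only its endo epimer can reach C3, so the aldol stores that configuration; C3 and C10 are fixed by the cage, with the hydroxyl expected away from the C8 methyls under reversible aldol conditions. The step needs C- over O-alkylation, attack at the prenyl-bearing and not the aroyl-bearing carbon, and an inert benzoyl oxygen; these are secured by the soft delocalised phenoxide in CH2Cl2, by the 1,3-relationship of the two prenyl-bearing carbons that alone matches the three-carbon bis-electrophile, and by the triisopropylsilyl ether.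

Step 10
Reactants: 20 adamantane aldol
Product: 22 7-endo-(hydroxymethyl)-4-hydroxy-8,8-dimethyl-1,5-bis(3-methylbut-2-enyl)-3-[3-(triisopropylsilyloxy)benzoyl]bicyclo[3.3.1]non-3-ene-2,9-dione, via ring-opened sodium enolate 21 (not isolated)
Conditions: NaOMe (1.0 equiv), THF/MeOH, −20 °C; then NaBH4, −40 °C; aq. NH4Cl
Reagents that add atoms: none
Why: Base-triggered retro-aldol cleavage of the C3–C10 bond with in situ hydride capture: the C10 alkoxide fragments directly to the far more stable sodium 2-acyl-1,3-diketone enolate 21, whose endo aldehyde NaBH4 should reduce faster than it can epimerise at C7 or reclose, while the enolate charge shields the C2, C4 and aroyl carbonyls and the C9 ketone is flanked by two quaternary carbons, so the endo C7 configuration stored in the cage passes unchanged to the hydroxymethyl group.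

Step 11
Reactants: 22 7-endo-(hydroxymethyl) triketone enol
Product: 23 7-endo-(hydroxymethyl)-4-methoxy-8,8-dimethyl-1,5-bis(3-methylbut-2-enyl)-3-[3-(triisopropylsilyloxy)benzoyl]bicyclo[3.3.1]non-3-ene-2,9-dione
Conditions: Me3SiCHN2, i-Pr2NEt, MeCN/MeOH, 0 °C
Reagents that add atoms: (trimethylsilyl)diazomethane, SMILES C[Si](C)(C)C=[N+]=[N-]
Why: O-methylation of an acidic vinylogous acid with trimethylsilyldiazomethane (proton transfer, then SN2 on the methyldiazonium ion) leaves the neutral primary alcohol alone; the less hindered C4 oxygen is expected to react, and any C2-O-methyl regioisomer would converge on the same target in step 14.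

Step 12
Reactants: 23 7-endo-(hydroxymethyl) C4-methyl enol ether
Product: 24 7-endo-(iodomethyl)-4-methoxy-8,8-dimethyl-1,5-bis(3-methylbut-2-enyl)-3-[3-(triisopropylsilyloxy)benzoyl]bicyclo[3.3.1]non-3-ene-2,9-dione
Conditions: I2, PPh3, imidazole, CH2Cl2, 0 → 23 °C
Reagents that add atoms: iodine, SMILES II
Why: Appel-type iodination: the primary alkoxyphosphonium ion is displaced by iodide in an SN2 reaction at C10, which is not a stereocentre, under conditions that leave the ketones, the enol ether, the silyl ether and the alkenes untouched.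

Step 13
Reactants: 24 7-endo-(iodomethyl) C4-methyl enol ether; 17 (E)-1-iodo-2,6-dimethylhepta-1,5-diene
Product: 26 7-endo-[(2E)-3,7-dimethylocta-2,6-dienyl]-4-methoxy-8,8-dimethyl-1,5-bis(3-methylbut-2-enyl)-3-[3-(triisopropylsilyloxy)benzoyl]bicyclo[3.3.1]non-3-ene-2,9-dione, via alkylzinc iodide 25 (not isolated)
Conditions: Zn dust (activated with BrCH2CH2Br and Me3SiCl), LiCl, THF, 35 °C; then 17, PdCl2(dppf) (5 mol %; dppf = 1,1'-bis(diphenylphosphino)ferrocene), THF, 23 → 45 °C
Reagents that add atoms: none
Why: Negishi sp3–sp2 cross-coupling: LiCl-assisted zinc insertion gives the ketone-tolerant alkylzinc iodide 25, which transmetalates to the alkenylpalladium iodide formed from 17 and reductively eliminates with retention of the E geometry, the wide-bite-angle dppf ligand disfavouring β-hydride elimination.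

Step 14
Reactants: 26 7-endo-geranyl C4-methyl enol ether silyl ether
Product: 27 (1S,5S,7S)-7-endo-[(2E)-3,7-dimethylocta-2,6-dienyl]-4-hydroxy-3-(3-hydroxybenzoyl)-8,8-dimethyl-1,5-bis(3-methylbut-2-enyl)bicyclo[3.3.1]non-3-ene-2,9-dione (CNP0290731.1)
Conditions: LiOH·H2O, dioxane/H2O, 90 °C; then dil. HCl to pH 4
Reagents that add atoms: lithium hydroxide, SMILES [Li+].[OH-] (its oxygen becomes the C4 enol oxygen)
Why: Hydroxide-mediated double deprotection: addition–elimination of hydroxide at C4 of the vinylogous methyl ester releases the enolised β-triketone, the same hydroxide cleaves the base-labile aryl silyl ether, and no stereocentre can epimerise because C1 and C5 are quaternary and C7 is not α to a carbonyl.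

**Compound list**

1 | phloroglucinol (benzene-1,3,5-triol) | Oc1cc(O)cc(O)c1 | starting material
2 | 3-hydroxybenzonitrile | N#Cc1cccc(O)c1 | starting material
3 | (3-hydroxyphenyl)(2,4,6-trihydroxyphenyl)methaniminium chloride | [NH2+]=C(c1cccc(O)c1)c1c(O)cc(O)cc1O.[Cl-] | intermediate
4 | (3-hydroxyphenyl)(2,4,6-trihydroxyphenyl)methanone | O=C(c1cccc(O)c1)c1c(O)cc(O)cc1O | intermediate
5 | prenyl bromide (1-bromo-3-methylbut-2-ene) | CC(C)=CCBr | starting material
6 | (3-hydroxyphenyl)[2,4,6-trihydroxy-3,5-bis(3-methylbut-2-enyl)phenyl]methanone | CC(C)=CCc1c(O)c(CC=C(C)C)c(O)c(C(=O)c2cccc(O)c2)c1O | intermediate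
7 | [2,4,6-trihydroxy-3,5-bis(3-methylbut-2-enyl)phenyl][3-(triisopropylsilyloxy)phenyl]methanone | CC(C)=CCc1c(O)c(CC=C(C)C)c(O)c(C(=O)c2cccc(O[Si](C(C)C)(C(C)C)C(C)C)c2)c1O | intermediate
8 | diethyl isopropylidenemalonate | CCOC(=O)C(=C(C)C)C(=O)OCC | starting material
9 | 2-(propan-2-ylidene)propane-1,3-diol | CC(C)=C(CO)CO | intermediate
10 | 2-methoxy-2-methyl-5-(propan-2-ylidene)-1,3-dioxane | COC1(C)OCC(=C(C)C)CO1 | intermediate
11 | 2-(hydroxymethyl)-3-methylbut-2-enyl acetate | CC(C)=C(CO)COC(C)=O | intermediate
12 | 2-(acetoxymethyl)-3-methylbut-2-enal | CC(C)=C(C=O)COC(C)=O | intermediate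
13 | 6-methylhept-5-en-2-one | CC(C)=CCCC(C)=O | starting material
14 | diethyl 6-methylhepta-1,5-dien-2-yl phosphate | C=C(CCC=C(C)C)OP(=O)(OCC)OCC | intermediate
15 | 6-methylhept-5-en-1-yne | C#CCCC=C(C)C | intermediate
16 | [(E)-2,6-dimethylhepta-1,5-dienyl]dimethylaluminium | C[Al](C)/C=C(\C)CCC=C(C)C | intermediate
17 | (E)-1-iodo-2,6-dimethylhepta-1,5-diene | I/C=C(\C)CCC=C(C)C | intermediate
18 | 4-(2-formyl-3-methylbut-2-enyl)-3,5-dihydroxy-4,6-bis(3-methylbut-2-enyl)-2-[3-(triisopropylsilyloxy)benzoyl]cyclohexa-2,5-dien-1-one; the quaternary ring carbon becomes C5 and is configured as in 20 | O=CC(=C(C)C)C[C@]1(CC=C(C)C)C(O)=C(CC=C(C)C)C(=O)C(C(=O)c2cccc(O[Si](C(C)C)(C(C)C)C(C)C)c2)=C1O | intermediate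
19 | 7-endo-formyl-4-hydroxy-8,8-dimethyl-1,5-bis(3-methylbut-2-enyl)-3-[3-(triisopropylsilyloxy)benzoyl]bicyclo[3.3.1]non-3-ene-2,9-dione (C1, C5, C7 as in 27) | O=C[C@H]1C[C@]2(CC=C(C)C)C(=O)[C@@](CC=C(C)C)(C(=O)C(C(=O)c3cccc(O[Si](C(C)C)(C(C)C)C(C)C)c3)=C2O)C1(C)C | intermediate
20 | adamantane aldol: the 2,4,9-trione of 19 with C3 (bearing the aroyl group) bonded to carbinol carbon C10 on C7; C10 hydroxyl toward C6, away from C8; C1, C5, C7 as in 27 | O[C@H]4[C@H]1C[C@]2(CC=C(C)C)C(=O)[C@@](CC=C(C)C)(C(=O)[C@@]4(C(=O)c3cccc(O[Si](C(C)C)(C(C)C)C(C)C)c3)C2=O)C1(C)C | intermediate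
21 | sodium 7-endo-formyl-8,8-dimethyl-1,5-bis(3-methylbut-2-enyl)-2,9-dioxo-3-[3-(triisopropylsilyloxy)benzoyl]bicyclo[3.3.1]non-3-en-4-olate (sodium enolate released by the retro-aldol; C1, C5, C7 as in 27) | [Na+].O=C[C@H]1C[C@]2(CC=C(C)C)C(=O)[C@@](CC=C(C)C)(C(=O)C(C(=O)c3cccc(O[Si](C(C)C)(C(C)C)C(C)C)c3)=C2[O-])C1(C)C | intermediate
22 | 7-endo-(hydroxymethyl)-4-hydroxy-8,8-dimethyl-1,5-bis(3-methylbut-2-enyl)-3-[3-(triisopropylsilyloxy)benzoyl]bicyclo[3.3.1]non-3-ene-2,9-dione | OC[C@H]1C[C@]2(CC=C(C)C)C(=O)[C@@](CC=C(C)C)(C(=O)C(C(=O)c3cccc(O[Si](C(C)C)(C(C)C)C(C)C)c3)=C2O)C1(C)C | intermediate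
23 | 7-endo-(hydroxymethyl)-4-methoxy-8,8-dimethyl-1,5-bis(3-methylbut-2-enyl)-3-[3-(triisopropylsilyloxy)benzoyl]bicyclo[3.3.1]non-3-ene-2,9-dione | OC[C@H]1C[C@]2(CC=C(C)C)C(=O)[C@@](CC=C(C)C)(C(=O)C(C(=O)c3cccc(O[Si](C(C)C)(C(C)C)C(C)C)c3)=C2OC)C1(C)C | intermediate
24 | 7-endo-(iodomethyl)-4-methoxy-8,8-dimethyl-1,5-bis(3-methylbut-2-enyl)-3-[3-(triisopropylsilyloxy)benzoyl]bicyclo[3.3.1]non-3-ene-2,9-dione | IC[C@H]1C[C@]2(CC=C(C)C)C(=O)[C@@](CC=C(C)C)(C(=O)C(C(=O)c3cccc(O[Si](C(C)C)(C(C)C)C(C)C)c3)=C2OC)C1(C)C | intermediate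
25 | alkylzinc iodide from 24 (C10–ZnI) | I[Zn]C[C@H]1C[C@]2(CC=C(C)C)C(=O)[C@@](CC=C(C)C)(C(=O)C(C(=O)c3cccc(O[Si](C(C)C)(C(C)C)C(C)C)c3)=C2OC)C1(C)C | intermediate
26 | 7-endo-[(2E)-3,7-dimethylocta-2,6-dienyl]-4-methoxy-8,8-dimethyl-1,5-bis(3-methylbut-2-enyl)-3-[3-(triisopropylsilyloxy)benzoyl]bicyclo[3.3.1]non-3-ene-2,9-dione | CC(C)=CCC/C(C)=C/C[C@H]1C[C@]2(CC=C(C)C)C(=O)[C@@](CC=C(C)C)(C(=O)C(C(=O)c3cccc(O[Si](C(C)C)(C(C)C)C(C)C)c3)=C2OC)C1(C)C | intermediate
27 | (1S,5S,7S)-7-endo-[(2E)-3,7-dimethylocta-2,6-dienyl]-4-hydroxy-3-(3-hydroxybenzoyl)-8,8-dimethyl-1,5-bis(3-methylbut-2-enyl)bicyclo[3.3.1]non-3-ene-2,9-dione (CNP0290731.1) | CC(C)=CCC/C(C)=C/C[C@H]1C[C@]2(CC=C(C)C)C(=O)[C@@](CC=C(C)C)(C(=O)C(C(=O)c3cccc(O)c3)=C2O)C1(C)C | target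

**Count and risks**

Total: 14 steps. Longest linear sequence: 9 steps (steps 1, 2, 3, 9, 10, 11, 12, 13, 14).

Steps most likely to fail:

1. Step 9. The chiral ion pair may discriminate poorly between the two enantiotopic faces of a prenyl-bearing carbon, and the aryl silyl ether may be partly lost under hydroxide. Fallback: starting from 7 and 12, the annulation is run with an achiral ammonium salt (Bu4NBr, CsOH·H2O, 4 Å MS, CH2Cl2, −50 °C) to give the racemic adamantane aldol F1. The rigid cage is then resolved by preparative chromatography on a chiral stationary phase (cellulose tris(3,5-dimethylphenylcarbamate)), and the route is rejoined at 20.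

2. Step 10. Borohydride may attack the ketones of the intact cage before the C3–C10 bond opens, or the ring-opened aldehyde may reclose or epimerise at C7 before it is reduced. Fallback: starting from 20, opening and reduction are separated. The cage is opened with KN(SiMe3)2 (1.0 equiv, THF, −78 → −20 °C) and the triketone enolate is capped at oxygen with MeOTf at −78 °C. This gives the endo aldehyde C4-methyl enol ether F2, which cannot reclose and whose conjugated carbonyls are deactivated. Reduction of the aldehyde alone (NaBH4, MeOH, −40 °C; aq. NH4Cl) then leads directly to 23, so step 11 is not needed.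

3. Step 13. Zinc insertion at the β-branched iodide may be incomplete, or the transient C10 radical or organozinc may add to the neighbouring C3=C4 enol ether and re-form a cage. Fallback: the polarity is reversed. Starting from 17, iodine–lithium exchange (t-BuLi, Et2O, −78 °C) gives the alkenyllithium F3, and ZnCl2 converts it into the alkenylzinc chloride F4. F4 is coupled with the intact alkyl iodide 24 under alkyl-electrophile Negishi conditions (Pd2(dba)3, tricyclopentylphosphine, N-methylimidazole, THF/NMP, 80 °C), in which zerovalent palladium attacks the primary iodide in an SN2-type oxidative addition. The route is rejoined at 26.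

**Further compounds**

F1 | step 9 | racemic adamantane aldol (20 together with its enantiomer) | O[C@H]4[C@H]1C[C@]2(CC=C(C)C)C(=O)[C@@](CC=C(C)C)(C(=O)[C@@]4(C(=O)c3cccc(O[Si](C(C)C)(C(C)C)C(C)C)c3)C2=O)C1(C)C.O[C@@H]4[C@@H]1C[C@@]2(CC=C(C)C)C(=O)[C@](CC=C(C)C)(C(=O)[C@]4(C(=O)c3cccc(O[Si](C(C)C)(C(C)C)C(C)C)c3)C2=O)C1(C)C
F2 | step 10 | 7-endo-formyl-4-methoxy-8,8-dimethyl-1,5-bis(3-methylbut-2-enyl)-3-[3-(triisopropylsilyloxy)benzoyl]bicyclo[3.3.1]non-3-ene-2,9-dione | O=C[C@H]1C[C@]2(CC=C(C)C)C(=O)[C@@](CC=C(C)C)(C(=O)C(C(=O)c3cccc(O[Si](C(C)C)(C(C)C)C(C)C)c3)=C2OC)C1(C)C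
F3 | step 13 | [(E)-2,6-dimethylhepta-1,5-dienyl]lithium | [Li]/C=C(\C)CCC=C(C)C
F4 | step 13 | [(E)-2,6-dimethylhepta-1,5-dienyl]zinc chloride | Cl[Zn]/C=C(\C)CCC=C(C)C
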